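## Structural features

Gnetucleistol F (15) is built on a 2,3-dihydrobenzofuran: benzo ring A is fused to dihydrofuran ring B, C7 carries a methoxy group and C5 an E-ethenyl bridge to a resorcinol ring D. C2 bears a 4-hydroxy-3,5-dimethoxyphenyl ring C and C3 a hydroxymethyl group; these two adjacent ring carbons are the only stereocentres, (2R,3S), with their substituents trans. The benzylic C2–O1 bond stands para to the phenolic oxygen of ring C, so base or acid can open ring B through a quinone methide and scramble C2 once that phenol is free. The hydroxystilbene is sensitive to light, acid and oxidants, and three phenols and a primary alcohol have to be carried or masked. The real difficulty is the absolute and relative configuration at C2 and C3 in a ring that offers no resident control element; the rest is aryl–alkene chemistry. The key step uses the fact that O1, C2 and C3, with ring C on C2 and ring A on C3, are the oxygen and the two alkene carbons of an E-stilbene with the C7a hydroxyl ortho to it, and that the carbon on C3 can enter at the oxidation level of carbon monoxide.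

## Logic of the disconnections

15 to 14: the three O–Si bonds (one on ring C, two on ring D) are cut. The ring-C phenol must stay capped to the end because, once free, it activates C2–O1 towards opening. Using one class of protecting group means a single final step. The forward step must be a buffered fluoride cleavage that does not leave phenoxides standing.

14 to 9 and 13: the C=C bond of the bridge is cut. This separates ring D as an achiral benzylic phosphonate and leaves the chiral core with a formyl group on C5. The forward olefination must be E-selective and must tolerate the free hydroxymethyl group on C3.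

9 to 8 to 7: no skeletal bond is cut; the formyl carbon on C5 and the hydroxymethyl carbon on C3 are both traced back to methyl esters. One reductant brings both to the alcohol level, and the difference between a benzylic and a non-benzylic alcohol then tells them apart. The forward steps must not enolise C3 and must oxidise only the benzylic alcohol.

7 to 6: O1–C2 and the bond from C3 to its carboxyl carbon are cut, and one molecule each of CO and methanol is removed. Ring B, two skeletal bonds and both stereocentres vanish, leaving a flat, achiral stilbene. The forward step must select one alkene face and must carbonylate the C3–palladium bond before β-hydride elimination.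

6 to 5 and 3: the bond between ring A and the alkene carbon that becomes C3 is cut. An aryl iodide ortho to the phenol and a styrene are each one or two steps from commercial material. A Heck coupling tolerates the free phenol, so no olefination has to be run on a salicylaldehyde whose phenoxide deactivates the carbonyl. The forward step must arylate the terminal alkene carbon and give the E isomer.

5 to 4, and 3 to 2 to 1: a C–I bond ortho to the hydroxyl, the terminal C=C bond and one O–Si bond are cut. The demands are ortho-selective iodination and a methylenation that spares the aryl silyl ether.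

13 to 12 to 11 to 10: the C–P, C–Br and three O–Si bonds are cut. Silylating all three hydroxyls and then converting only the alkyl silyl ether into the bromide avoids having to tell phenols from the benzylic alcohol at the silylation stage.

## Other disconnections considered

Alternative 1: The cut is made in ring D. The two ring bonds flanking the carbon that carries the bridge are broken, so that this carbon becomes the carbonyl carbon of a cinnamoyl unit and the other five ring carbons are those of pentane-2,4-dione A3. In the forward step the dianion of A3 (LiN(i-Pr)2) would be acylated at its terminal carbon by the Weinreb cinnamamide A2. Aqueous KOH added to the same flask would then let the terminal methyl carbon of triketone A4 add to the cinnamoyl carbonyl, and loss of water would aromatise the ring to A1, the bis(methoxymethyl) ether of 15.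
- In its favour: ring D arises with both hydroxyls free, so the three-step branch to 13 and its silyl groups disappear, and a cheap five-carbon unit is used.
- Against it here: the cut lies in the periphery and leaves C2 and C3 untouched, so A2 must still come from a route that solves the stereochemical problem, for example through 7. The enone of A2 offers the dianion a 1,4-addition, and A4 can close through oxygen or be cleaved by hydroxide. The methoxymethyl ethers of A1 must finally be removed with acid, next to a benzylic ether para to an oxygen and an acid-sensitive hydroxystilbene.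
- Comparison, structure: the two plans are not rivals, since this one builds an achiral arene and the chosen one the stereogenic ring.
- Comparison, mechanism: the alternative rests on condensations of a known type and is in that respect the better, since step 5 has no direct precedent.
- Comparison, step economy: the alternative is about equal or slightly better in total count (no branch, one more linear step). The chosen plan is the better in the safety of the last deprotection.

Alternative 2: The cuts are O1–C2 and C2–C3, so that C2 with ring C is taken out as a one-carbon unit and O1, C7a, C3a and C3 remain as a four-atom unit. In the forward step Cs2CO3 would expel sulfinate from sulfone A6 to give ortho-quinone methide A8 and would deprotonate the chiral sulfonium salt A7. The ylide carbon would add to the methide carbon (C2–C3) and the phenoxide would displace the sulfide (O1–C2, 5-exo-tet), giving A5.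
- In its favour: such [4+1] annulations are an established reaction class with a built-in preference for the trans product. Ring B and both stereocentres arise in one step, and the C3 substituent enters as a protected hydroxymethyl group, so no redox adjustment follows.
- Against it here: A8 has a CH2 group on the methide carbon and can tautomerise to a vinylphenol before it is trapped. The benzyl group of A7 is very electron-rich, so the salt may ionise or alkylate the phenoxide of A6 at oxygen, and carbonate may unmask the silyl-protected phenol para to the sulfonium carbon. Absolute control depends on a stoichiometric chiral sulfur unit and on a face-selective, irreversible addition of a semi-stabilised ylide, neither of which is assured. The C5 bromide must still be turned into the bridge to ring D.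
- Comparison, structure: the plans are equal, each closing ring B from two aryl building blocks with both stereocentres.
- Comparison, mechanism: the alternative is the better in precedent of the reaction type and the equal in relative configuration. The chosen plan, if its ligand control holds, uses a catalytic rather than a stoichiometric chiral source.
- Comparison, step economy: the alternative saves the reduction and oxidation of steps 6 and 7 (better) but spends a similar number of steps on A6 and A7, so the totals should be about equal.

Alternative 3: The cuts are the C2–aryl bond to ring C and O1–C2, which opens ring B to an α-aryl aldehyde whose stereocentre is the future C3. In the forward step the Grignard reagent A11 would add to aldehyde A10 at low temperature (C2–aryl). A quench with HCl in methanol would remove the methoxymethyl and silyl groups, ionise the new benzylic alcohol to a cation stabilised by the para oxygen of ring C, and let the C7a hydroxyl close ring B (O1–C2, 5-exo), giving A9.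
- In its favour: only C3 is set from outside, by enzymatic desymmetrisation of the prochiral diol A12. C2 then follows under thermodynamic control because the closure is reversible, so the facial selectivity of the Grignard addition does not matter. All reactions are of known types, and deprotection and ring closure are merged.
- Against it here: A10 has an acidic hydrogen at its stereocentre between an aryl ring and a formyl group, so racemisation by enolisation threatens during its preparation and under the basic Grignard reagent. Methanol competes with the phenol for the cation. The way from A12 to A10 costs several protecting-group and redox steps. A9 has a free ring-C phenol that would need capping again before the bridge is built at the C5 bromide.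
- Comparison, structure: the alternative is the better in how it controls C2 (equilibration rather than kinetic face selection) and the worse in how it guards C3, which the chosen plan creates inside the ring in its stable orientation.
- Comparison, mechanism: the alternative is the better in precedent.
- Comparison, step economy: the alternative is the worse, since the linear sequence to A10 alone should be about as long as the whole route to 7.

Key step: step 5

Remark on descriptors: the trans diester 7 is (2R,3R) and the target is (2R,3S); the change at C3 comes from CIP priorities (CO2Me versus CH2OH), not from a change of geometry. The supplied structures of the precursor, the key product and the target were checked and needed no correction.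

Remark: the sense of induction of the ligand in step 5 cannot be predicted with confidence; one calibration run settles the choice between the antipodes of Bn-BOXAX, 2,2'-bis(4-benzyl-4,5-dihydro-1,3-oxazol-2-yl)-1,1'-binaphthyl (the diastereomer with like descriptors at the axis and both oxazoline centres).

## Route

Step 1
Reactants: 1 syringaldehyde (4-hydroxy-3,5-dimethoxybenzaldehyde)
Product: 2 3,5-dimethoxy-4-(triisopropylsilyloxy)benzaldehyde
Conditions: TIPSCl, imidazole, DMAP (cat.), DMF, 40 °C
Reagents that add atoms: triisopropylsilyl chloride, CC(C)[Si](Cl)(C(C)C)C(C)C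
Why: O-silylation of an acidic phenol with a silyl chloride and imidazole; the bulky silyl group between two methoxy groups should withstand amine base, hydride, MnO2 and a phosphonate anion and still leave with fluoride at the end.

Step 2
Reactants: 2 3,5-dimethoxy-4-(triisopropylsilyloxy)benzaldehyde
Product: 3 3,5-dimethoxy-4-(triisopropylsilyloxy)styrene, i.e. (4-ethenyl-2,6-dimethoxyphenoxy)triisopropylsilane
Conditions: Ph3PCH3Br, KOtBu, THF, 0 °C to rt
Reagents that add atoms: methyltriphenylphosphonium bromide, C[P+](c1ccccc1)(c1ccccc1)c1ccccc1.[Br-]
Why: Wittig methylenation of an aromatic aldehyde; the ylide is preformed with slightly less than one equivalent of base so that no free alkoxide remains to attack the aryl silyl ether.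

Step 3
Reactants: 4 methyl vanillate (methyl 4-hydroxy-3-methoxybenzoate)
Product: 5 methyl 4-hydroxy-3-iodo-5-methoxybenzoate
Conditions: NIS, CF3CO2H (cat.), MeCN, rt
Reagents that add atoms: N-iodosuccinimide, O=C1CCC(=O)N1I
Why: Electrophilic aromatic iodination; the hydroxyl is the strongest director and its para position is blocked by the ester, so iodine should enter the one free ortho position.

Step 4
Reactants: 5 methyl 4-hydroxy-3-iodo-5-methoxybenzoate and 3 3,5-dimethoxy-4-(triisopropylsilyloxy)styrene
Product: 6 methyl 4-hydroxy-3-methoxy-5-[(E)-2-[3,5-dimethoxy-4-(triisopropylsilyloxy)phenyl]ethenyl]benzoate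
Conditions: Pd(OAc)2 (5 mol %), P(o-tol)3 (12 mol %), Et3N, DMF, 90 °C
Reagents that add atoms: none
Why: Mizoroki–Heck reaction; oxidative addition into the C–I bond (activated by the para ester), syn-carbopalladation at the terminal styrene carbon and syn-β-hydride elimination should give the E-stilbene. The free phenol and the aryl silyl ether are compatible with the amine base, so no phenol protection is needed.

Step 5
Reactants: 6 methyl 4-hydroxy-3-methoxy-5-[(E)-2-[3,5-dimethoxy-4-(triisopropylsilyloxy)phenyl]ethenyl]benzoate
Product: 7 dimethyl (2R,3R)-2-[3,5-dimethoxy-4-(triisopropylsilyloxy)phenyl]-7-methoxy-2,3-dihydro-1-benzofuran-3,5-dicarboxylate (2,3-trans)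
Conditions: Pd(OCOCF3)2 (10 mol %), Bn-BOXAX (20 mol %, enantiomer giving the 2R series), p-benzoquinone (4 equiv), CO (1 atm), MeOH/CH2Cl2, rt
Reagents that add atoms: carbon monoxide, [C-]#[O+]; methanol, CO
Why: Proposed new method: divalent palladium carrying the chiral bisoxazoline binds the stilbene alkene of 6 and the C7a phenol oxygen adds to the alkene carbon bearing ring C (O1–C2), the only closure open to it and a 5-endo-trig cyclisation made feasible by metal activation; the benzylic C3–palladium bond then inserts CO and the acylpalladium is cleaved by methanol (C3–carboxyl carbon), releasing zerovalent palladium that p-benzoquinone reoxidises. The closest known reaction types are the alkoxypalladation–methoxycarbonylation of hydroxyalkenes, the enantioselective domino Wacker–carbonylation of alkenylphenols with this catalyst family, and the 5-endo oxypalladation of 2-hydroxystilbenes that ends in β-hydride loss to 2-arylbenzofurans; what is new is the interception of that last pathway by CO on a 1,2-diaryl alkene. C2 is set by the ligand, which decides the alkene face to which oxygen is delivered. C3 follows from the stereospecific course: anti attack on the E-alkene places palladium trans to ring C and CO inserts with retention, giving the trans diester; a syn pathway would give the less stable C3 epimer, which base can equilibrate to trans without touching C2 because ring opening from the C3 enolate is the reverse of a disfavoured 5-endo closure. The step needs carbonylation to outrun β-hydride elimination, which CO saturation and the chelating ligand serve by filling the coordination site that elimination requires. The para ester makes the ring-A phenol acidic enough to engage palladium yet hard for the quinone to oxidise, and the silyl ether keeps the ring-C phenol out of the reaction.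

Step 6
Reactants: 7 dimethyl (2R,3R)-2-[3,5-dimethoxy-4-(triisopropylsilyloxy)phenyl]-7-methoxy-2,3-dihydro-1-benzofuran-3,5-dicarboxylate
Product: 8 [(2R,3S)-2-[3,5-dimethoxy-4-(triisopropylsilyloxy)phenyl]-7-methoxy-2,3-dihydro-1-benzofuran-3,5-diyl]dimethanol
Conditions: i-Bu2AlH (6 equiv), CH2Cl2, −78 to 0 °C; aq. potassium sodium tartrate
Reagents that add atoms: none
Why: Hydride reduction of both esters to primary alcohols; at low temperature hydride addition should outrun enolisation at C3, which in any case already sits in its more stable trans arrangement, and the aryl silyl ether is not attacked. C2 and C3 keep their geometry (the C3 descriptor changes only by priority).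

Step 7
Reactants: 8 [(2R,3S)-2-[3,5-dimethoxy-4-(triisopropylsilyloxy)phenyl]-7-methoxy-2,3-dihydro-1-benzofuran-3,5-diyl]dimethanol
Product: 9 (2R,3S)-2-[3,5-dimethoxy-4-(triisopropylsilyloxy)phenyl]-3-(hydroxymethyl)-7-methoxy-2,3-dihydro-1-benzofuran-5-carbaldehyde
Conditions: MnO2 (activated, excess), CH2Cl2, rt
Reagents that add atoms: none
Why: MnO2 oxidation is selective for benzylic alcohols; the CH2OH on ring A is attached directly to the arene, whereas the C3 hydroxymethyl is an ordinary primary alcohol and should be left. No free phenol is present to be oxidised.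

Step 8
Reactants: 10 3,5-dihydroxybenzyl alcohol
Product: 11 tert-butyl{[3,5-bis(tert-butyldimethylsilyloxy)phenyl]methoxy}dimethylsilane
Conditions: TBSCl (3.5 equiv), imidazole, DMF, rt
Reagents that add atoms: tert-butyldimethylsilyl chloride, CC(C)(C)[Si](C)(C)Cl
Why: Exhaustive O-silylation with silyl chloride and imidazole; protecting all three hydroxyls avoids any need to tell phenols from the alcohol at this stage.

Step 9
Reactants: 11 tert-butyl{[3,5-bis(tert-butyldimethylsilyloxy)phenyl]methoxy}dimethylsilane
Product: 12 3,5-bis(tert-butyldimethylsilyloxy)benzyl bromide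
Conditions: Ph3PBr2, CH2Cl2, 0 °C to rt
Reagents that add atoms: dibromotriphenylphosphorane, BrP(Br)(c1ccccc1)(c1ccccc1)c1ccccc1
Why: Direct conversion of an alkyl silyl ether into a bromide (the oxygen is activated on phosphorus, silyl bromide leaves, and bromide displaces at the benzylic carbon by SN2); aryl silyl ethers cannot be displaced at an sp2 carbon and should stay.

Step 10
Reactants: 12 3,5-bis(tert-butyldimethylsilyloxy)benzyl bromide
Product: 13 diethyl {[3,5-bis(tert-butyldimethylsilyloxy)phenyl]methyl}phosphonate
Conditions: P(OEt)3, neat, 130 °C
Reagents that add atoms: triethyl phosphite, CCOP(OCC)OCC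
Why: Michaelis–Arbuzov reaction of a benzylic bromide; the aryl silyl ethers are thermally stable under these neutral conditions.

Step 11
Reactants: 9 (2R,3S)-2-[3,5-dimethoxy-4-(triisopropylsilyloxy)phenyl]-3-(hydroxymethyl)-7-methoxy-2,3-dihydro-1-benzofuran-5-carbaldehyde and 13 diethyl {[3,5-bis(tert-butyldimethylsilyloxy)phenyl]methyl}phosphonate
Product: 14 [(2R,3S)-5-[(E)-2-[3,5-bis(tert-butyldimethylsilyloxy)phenyl]ethenyl]-2-[3,5-dimethoxy-4-(triisopropylsilyloxy)phenyl]-7-methoxy-2,3-dihydro-1-benzofuran-3-yl]methanol
Conditions: 13 (2.2 equiv), KN(SiMe3)2 (2.1 equiv), THF, −78 °C; then 9, −78 °C to rt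
Reagents that add atoms: none
Why: Horner–Wadsworth–Emmons olefination; benzylic phosphonate anions and aromatic aldehydes give E-stilbenes through reversible addition and elimination from the anti adduct. One equivalent of anion is spent on the free hydroxyl, which then stands by as its alkoxide, and the base is kept in slight deficit to the phosphonate so that the silyl ethers see no free amide.

Step 12
Reactants: 14 [(2R,3S)-5-[(E)-2-[3,5-bis(tert-butyldimethylsilyloxy)phenyl]ethenyl]-2-[3,5-dimethoxy-4-(triisopropylsilyloxy)phenyl]-7-methoxy-2,3-dihydro-1-benzofuran-3-yl]methanol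
Product: 15 gnetucleistol F, 5-[(E)-2-[(2R,3S)-2-(4-hydroxy-3,5-dimethoxyphenyl)-3-(hydroxymethyl)-7-methoxy-2,3-dihydro-1-benzofuran-5-yl]ethenyl]benzene-1,3-diol
Conditions: Bu4NF (4 equiv), AcOH (4 equiv), THF, 0 °C to rt, dark, argon
Reagents that add atoms: none
Why: Fluoride cleavage of the three aryl silyl ethers, driven by Si–F bond formation; acetic acid protonates the phenoxides as they form, so that the C2–O1 bond para to the new ring-C phenol should not open through a quinone methide. No stereocentre is touched.

## Compound list

1 | syringaldehyde (4-hydroxy-3,5-dimethoxybenzaldehyde) | COc1cc(C=O)cc(OC)c1O | starting material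
2 | 3,5-dimethoxy-4-(triisopropylsilyloxy)benzaldehyde | COc1cc(C=O)cc(OC)c1O[Si](C(C)C)(C(C)C)C(C)C | intermediate
3 | 3,5-dimethoxy-4-(triisopropylsilyloxy)styrene | COc1cc(C=C)cc(OC)c1O[Si](C(C)C)(C(C)C)C(C)C | intermediate
4 | methyl vanillate (methyl 4-hydroxy-3-methoxybenzoate) | COc1cc(C(=O)OC)ccc1O | starting material
5 | methyl 4-hydroxy-3-iodo-5-methoxybenzoate | COc1cc(C(=O)OC)cc(I)c1O | intermediate
6 | methyl 4-hydroxy-3-methoxy-5-[(E)-2-[3,5-dimethoxy-4-(triisopropylsilyloxy)phenyl]ethenyl]benzoate | COc1cc(/C=C/c2cc(C(=O)OC)cc(OC)c2O)cc(OC)c1O[Si](C(C)C)(C(C)C)C(C)C | intermediate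
7 | dimethyl (2R,3R)-2-[3,5-dimethoxy-4-(triisopropylsilyloxy)phenyl]-7-methoxy-2,3-dihydro-1-benzofuran-3,5-dicarboxylate (trans) | COc1cc([C@@H]2Oc3c(OC)cc(C(=O)OC)cc3[C@H]2C(=O)OC)cc(OC)c1O[Si](C(C)C)(C(C)C)C(C)C | intermediate
8 | [(2R,3S)-2-[3,5-dimethoxy-4-(triisopropylsilyloxy)phenyl]-7-methoxy-2,3-dihydro-1-benzofuran-3,5-diyl]dimethanol | COc1cc([C@@H]2Oc3c(OC)cc(CO)cc3[C@H]2CO)cc(OC)c1O[Si](C(C)C)(C(C)C)C(C)C | intermediate
9 | (2R,3S)-2-[3,5-dimethoxy-4-(triisopropylsilyloxy)phenyl]-3-(hydroxymethyl)-7-methoxy-2,3-dihydro-1-benzofuran-5-carbaldehyde | COc1cc([C@@H]2Oc3c(OC)cc(C=O)cc3[C@H]2CO)cc(OC)c1O[Si](C(C)C)(C(C)C)C(C)C | intermediate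
10 | 3,5-dihydroxybenzyl alcohol | OCc1cc(O)cc(O)c1 | starting material
11 | tert-butyl{[3,5-bis(tert-butyldimethylsilyloxy)phenyl]methoxy}dimethylsilane | CC(C)(C)[Si](C)(C)OCc1cc(O[Si](C)(C)C(C)(C)C)cc(O[Si](C)(C)C(C)(C)C)c1 | intermediate
12 | 3,5-bis(tert-butyldimethylsilyloxy)benzyl bromide | BrCc1cc(O[Si](C)(C)C(C)(C)C)cc(O[Si](C)(C)C(C)(C)C)c1 | intermediate
13 | diethyl {[3,5-bis(tert-butyldimethylsilyloxy)phenyl]methyl}phosphonate | CCOP(=O)(Cc1cc(O[Si](C)(C)C(C)(C)C)cc(O[Si](C)(C)C(C)(C)C)c1)OCC | intermediate
14 | [(2R,3S)-5-[(E)-2-[3,5-bis(tert-butyldimethylsilyloxy)phenyl]ethenyl]-2-[3,5-dimethoxy-4-(triisopropylsilyloxy)phenyl]-7-methoxy-2,3-dihydro-1-benzofuran-3-yl]methanol | COc1cc([C@@H]2Oc3c(OC)cc(/C=C/c4cc(O[Si](C)(C)C(C)(C)C)cc(O[Si](C)(C)C(C)(C)C)c4)cc3[C@H]2CO)cc(OC)c1O[Si](C(C)C)(C(C)C)C(C)C | intermediate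
15 | gnetucleistol F | COc1cc([C@@H]2Oc3c(OC)cc(/C=C/c4cc(O)cc(O)c4)cc3[C@H]2CO)cc(OC)c1O | target

## Step count and risks

Total step count: 12. Longest linear sequence: 8 steps (steps 1, 2, 4, 5, 6, 7, 11, 12, from 1 to 15).

Step 5 (key step, the one proposed as new). Most likely failures:
- β-hydride elimination with aromatisation of ring B may outrun CO insertion, because the benzylic palladium intermediate has a syn hydrogen on C2.
- Facial selectivity may be poor, since a 1,2-diaryl E-alkene gives the ligand little to distinguish.
- CO may reduce divalent palladium before turnover.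
- A syn-oxypalladation pathway may lose relative control at C3.

Fallback, known reactions only, setting out from 2 and 5 and coming back at 7:
- 2 is reduced with NaBH4 (MeOH/THF, 0 °C) to [3,5-dimethoxy-4-(triisopropylsilyloxy)phenyl]methanol F1.
- An Appel reaction (CBr4, PPh3, CH2Cl2, 0 °C) converts it into [4-(bromomethyl)-2,6-dimethoxyphenoxy]triisopropylsilane F2.
- Williamson etherification of 5 with F2 (K2CO3, acetone, reflux) should give methyl 4-{[3,5-dimethoxy-4-(triisopropylsilyloxy)phenyl]methoxy}-3-iodo-5-methoxybenzoate F3.
- Palladium-catalysed coupling of the aryl iodide with methyl diazoacetate (Pd(PPh3)4, Ag2CO3, Et3N, toluene, rt) should give methyl 3-(1-diazo-2-methoxy-2-oxoethyl)-4-{[3,5-dimethoxy-4-(triisopropylsilyloxy)phenyl]methoxy}-5-methoxybenzoate F4.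
- A chiral dirhodium tetracarboxylate, Rh2(S-PTTL)4 (dirhodium tetrakis[N-phthaloyl-(S)-tert-leucinate], or its antipode as needed for 2R), in toluene at −60 °C should insert the carbenoid into the benzylic C–H bond of the ether (C2–C3 bond, five-membered ring). This gives dimethyl (2R,3S)-2-[3,5-dimethoxy-4-(triisopropylsilyloxy)phenyl]-7-methoxy-2,3-dihydro-1-benzofuran-3,5-dicarboxylate (cis) F5.
- NaOMe in MeOH epimerises C3 of F5 to the trans diester 7. The same treatment would correct a cis-rich outcome of step 5 itself.

Step 4. The ortho phenoxide may slow the catalyst, the electron-rich styrene may be arylated at its internal carbon or oligomerise on heating, and the silyl ether may be lost thermally. Fallback, setting out from 4 and 2 and coming back at 6: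
- Duff formylation of 4 (hexamethylenetetramine, CF3CO2H, reflux; aq. HCl) gives methyl 3-formyl-4-hydroxy-5-methoxybenzoate F6.
- 2 is taken through the alcohol F1 and the bromide F2 as above, and an Arbuzov reaction (P(OEt)3, 120 °C) gives diethyl {[3,5-dimethoxy-4-(triisopropylsilyloxy)phenyl]methyl}phosphonate F7.
- Horner–Wadsworth–Emmons olefination of F6 with F7 (NaH, 3 equiv, THF/DMF, 0 °C to rt, the aldehyde reacting as its phenoxide) should give 6.

Step 11. The alkoxide of the free hydroxymethyl group may consume anion, or may take a silyl group from an aryl silyl ether, leaving a phenoxide that stalls the olefination. Fallback, setting out from 9 and coming back at 15: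
- 9 is silylated (TBSCl, imidazole, DMF) to (2R,3S)-3-[(tert-butyldimethylsilyloxy)methyl]-2-[3,5-dimethoxy-4-(triisopropylsilyloxy)phenyl]-7-methoxy-2,3-dihydro-1-benzofuran-5-carbaldehyde F8.
- Olefination with 13 (KN(SiMe3)2, THF) gives the fully silylated stilbene, tert-butyl{[(2R,3S)-5-[(E)-2-[3,5-bis(tert-butyldimethylsilyloxy)phenyl]ethenyl]-2-[3,5-dimethoxy-4-(triisopropylsilyloxy)phenyl]-7-methoxy-2,3-dihydro-1-benzofuran-3-yl]methoxy}dimethylsilane F9.
- Bu4NF/AcOH in THF removes all four silyl groups to give 15, at no extra cost in steps beyond the silylation.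

Step 12. Once the ring-C phenoxide is unmasked, ring B may open through a quinone methide with epimerisation at C2, and the free hydroxystilbene may isomerise or oxidise in a basic medium. Fallback, setting out from 14 and coming back at 15:
- Acetylation of the primary alcohol (Ac2O, pyridine), followed in the same flask by fluoride-triggered exchange of silyl for acetyl (CsF, excess Ac2O, DMF), traps each phenoxide as it forms. This gives the non-phenolic, purifiable tetraacetate [(2R,3S)-2-(4-acetoxy-3,5-dimethoxyphenyl)-5-[(E)-2-(3,5-diacetoxyphenyl)ethenyl]-7-methoxy-2,3-dihydro-1-benzofuran-3-yl]methyl acetate F10.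
- Brief methanolysis (K2CO3, MeOH, 0 °C, prompt neutralisation) then releases 15 in a protic medium.

## Further compounds

F1 | step 5 | [3,5-dimethoxy-4-(triisopropylsilyloxy)phenyl]methanol | COc1cc(CO)cc(OC)c1O[Si](C(C)C)(C(C)C)C(C)C
F2 | step 5 | [4-(bromomethyl)-2,6-dimethoxyphenoxy]triisopropylsilane | COc1cc(CBr)cc(OC)c1O[Si](C(C)C)(C(C)C)C(C)C
F3 | step 5 | methyl 4-{[3,5-dimethoxy-4-(triisopropylsilyloxy)phenyl]methoxy}-3-iodo-5-methoxybenzoate | COc1cc(COc2c(I)cc(C(=O)OC)cc2OC)cc(OC)c1O[Si](C(C)C)(C(C)C)C(C)C
F4 | step 5 | methyl 3-(1-diazo-2-methoxy-2-oxoethyl)-4-{[3,5-dimethoxy-4-(triisopropylsilyloxy)phenyl]methoxy}-5-methoxybenzoate | COc1cc(COc2c(OC)cc(C(=O)OC)cc2C(=[N+]=[N-])C(=O)OC)cc(OC)c1O[Si](C(C)C)(C(C)C)C(C)C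
F5 | step 5 | dimethyl (2R,3S)-2-[3,5-dimethoxy-4-(triisopropylsilyloxy)phenyl]-7-methoxy-2,3-dihydro-1-benzofuran-3,5-dicarboxylate (cis) | COc1cc([C@@H]2Oc3c(OC)cc(C(=O)OC)cc3[C@@H]2C(=O)OC)cc(OC)c1O[Si](C(C)C)(C(C)C)C(C)C
F6 | step 4 | methyl 3-formyl-4-hydroxy-5-methoxybenzoate | COc1cc(C(=O)OC)cc(C=O)c1O
F7 | step 4 | diethyl {[3,5-dimethoxy-4-(triisopropylsilyloxy)phenyl]methyl}phosphonate | CCOP(=O)(Cc1cc(OC)c(O[Si](C(C)C)(C(C)C)C(C)C)c(OC)c1)OCC
F8 | step 11 | (2R,3S)-3-[(tert-butyldimethylsilyloxy)methyl]-2-[3,5-dimethoxy-4-(triisopropylsilyloxy)phenyl]-7-methoxy-2,3-dihydro-1-benzofuran-5-carbaldehyde | COc1cc([C@@H]2Oc3c(OC)cc(C=O)cc3[C@H]2CO[Si](C)(C)C(C)(C)C)cc(OC)c1O[Si](C(C)C)(C(C)C)C(C)C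
F9 | step 11 | tert-butyl{[(2R,3S)-5-[(E)-2-[3,5-bis(tert-butyldimethylsilyloxy)phenyl]ethenyl]-2-[3,5-dimethoxy-4-(triisopropylsilyloxy)phenyl]-7-methoxy-2,3-dihydro-1-benzofuran-3-yl]methoxy}dimethylsilane | COc1cc([C@@H]2Oc3c(OC)cc(/C=C/c4cc(O[Si](C)(C)C(C)(C)C)cc(O[Si](C)(C)C(C)(C)C)c4)cc3[C@H]2CO[Si](C)(C)C(C)(C)C)cc(OC)c1O[Si](C(C)C)(C(C)C)C(C)C
F10 | step 12 | [(2R,3S)-2-(4-acetoxy-3,5-dimethoxyphenyl)-5-[(E)-2-(3,5-diacetoxyphenyl)ethenyl]-7-methoxy-2,3-dihydro-1-benzofuran-3-yl]methyl acetate | COc1cc([C@@H]2Oc3c(OC)cc(/C=C/c4cc(OC(C)=O)cc(OC(C)=O)c4)cc3[C@H]2COC(C)=O)cc(OC)c1OC(C)=O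
A1 | alternative 1 | gnetucleistol F bis(methoxymethyl) ether | COCOc1c(OC)cc([C@@H]2Oc3c(OC)cc(/C=C/c4cc(O)cc(O)c4)cc3[C@H]2COCOC)cc1OC
A2 | alternative 1 | (E)-3-[(2R,3S)-2-[3,5-dimethoxy-4-(methoxymethoxy)phenyl]-7-methoxy-3-(methoxymethoxymethyl)-2,3-dihydro-1-benzofuran-5-yl]-N-methoxy-N-methylprop-2-enamide | COCOc1c(OC)cc([C@@H]2Oc3c(OC)cc(/C=C/C(=O)N(C)OC)cc3[C@H]2COCOC)cc1OC
A3 | alternative 1 | pentane-2,4-dione | CC(=O)CC(C)=O
A4 | alternative 1 | (E)-8-[(2R,3S)-2-[3,5-dimethoxy-4-(methoxymethoxy)phenyl]-7-methoxy-3-(methoxymethoxymethyl)-2,3-dihydro-1-benzofuran-5-yl]oct-7-ene-2,4,6-trione | COCOc1c(OC)cc([C@@H]2Oc3c(OC)cc(/C=C/C(=O)CC(=O)CC(C)=O)cc3[C@H]2COCOC)cc1OC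
A5 | alternative 2 | (2R,3S)-5-bromo-3-(tert-butyldimethylsilyloxymethyl)-2-[3,5-dimethoxy-4-(triisopropylsilyloxy)phenyl]-7-methoxy-2,3-dihydro-1-benzofuran | COc1cc([C@@H]2Oc3c(OC)cc(Br)cc3[C@H]2CO[Si](C)(C)C(C)(C)C)cc(OC)c1O[Si](C(C)C)(C(C)C)C(C)C
A6 | alternative 2 | 4-bromo-2-[2-(tert-butyldimethylsilyloxy)-1-(4-methylphenylsulfonyl)ethyl]-6-methoxyphenol (racemic) | COc1cc(Br)cc(C(CO[Si](C)(C)C(C)(C)C)S(=O)(=O)c2ccc(C)cc2)c1O
A7 | alternative 2 | (2R,5R)-1-{[3,5-dimethoxy-4-(triisopropylsilyloxy)phenyl]methyl}-2,5-dimethylthiolan-1-ium tetrafluoroborate | COc1cc(C[S+]2[C@H](C)CC[C@H]2C)cc(OC)c1O[Si](C(C)C)(C(C)C)C(C)C.F[B-](F)(F)F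
A8 | alternative 2 | 4-bromo-6-[2-(tert-butyldimethylsilyloxy)ethylidene]-2-methoxycyclohexa-2,4-dien-1-one | COC1=CC(Br)=CC(=CCO[Si](C)(C)C(C)(C)C)C1=O
A9 | alternative 3 | (2R,3S)-5-bromo-2-(4-hydroxy-3,5-dimethoxyphenyl)-3-(hydroxymethyl)-7-methoxy-2,3-dihydro-1-benzofuran | COc1cc([C@@H]2Oc3c(OC)cc(Br)cc3[C@H]2CO)cc(OC)c1O
A10 | alternative 3 | (2S)-2-[5-bromo-3-methoxy-2-(methoxymethoxy)phenyl]-3-(tert-butyldimethylsilyloxy)propanal | COCOc1c(OC)cc(Br)cc1[C@H](C=O)CO[Si](C)(C)C(C)(C)C
A11 | alternative 3 | [3,5-dimethoxy-4-(triisopropylsilyloxy)phenyl]magnesium bromide | COc1cc([Mg]Br)cc(OC)c1O[Si](C(C)C)(C(C)C)C(C)C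
A12 | alternative 3 | 2-[5-bromo-3-methoxy-2-(methoxymethoxy)phenyl]propane-1,3-diol | COCOc1c(OC)cc(Br)cc1C(CO)CO
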